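**Retrosynthetic overview**

1. The octenoate, N-Boc and O-TBS groups are handled last. C5 comes from hydrogenation of a C5=C1' alkylidene and the C3 carbinol from a C3 ketone.
2. Key disconnection C4a–C5: nickel-catalysed reductive alkyne–enone cyclisation of a monocyclic 2,6-trans N-Boc-dihydropyridin-3-one. The enabling feature is that C4a is the β-carbon of the C3(=O)–C4=C4a enone inside the piperidine ring, while C5 bears an exocyclic carbon (C1'). A C5≡C1' alkyne on the C8a–C8–C7–C6 tether therefore closes the carbocycle C4a/C5/C6/C7/C8/C8a and brings the whole side chain with it.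
3. The piperidinone comes from aza-Achmatowicz dearomatisation of a 2,5-disubstituted furan (furan C2–C5 = C3, C4, C4a, C8a), followed by silane reduction that sets C8a trans to the C2 methyl.
4. The furan is assembled by B-alkyl Suzuki–Miyaura coupling of a bromofuryl carbamate (from (R)-1-(furan-2-yl)ethanamine, source of C2) with a skipped enyne carrying the C5' carbinol (from (R)-2-propyloxirane).
5. Ring order: piperidine ring N1–C2–C3–C4–C4a–C8a first (step 8), carbocycle last (step 10).

Key step: step 10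

Remark: (R)-2-propyloxirane (1) and (R)-1-(furan-2-yl)ethan-1-amine (9, free base) are taken as purchasable single enantiomers; C6 of hemiaminal 14 is left undefined because step 9 destroys it.

**Route**

Step 1
Reactants: 1 (R)-2-propyloxirane; 2 (4-bromobut-1-yn-1-yl)trimethylsilane
Product: 4 (R)-9-(trimethylsilyl)non-8-yn-4-ol, via Grignard reagent 3 (not isolated)
Conditions: 2, Mg, THF, rt; then CuI (10 mol %), 1, −30 → 0 °C; H2O quench
Reagents that add atoms: magnesium, [Mg] (present in intermediate 3 only)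
Why: Copper-catalysed Grignard opening of a terminal epoxide occurs at the unsubstituted carbon, so the C–O stereocentre of 1 (C5' of the target, R) is carried over untouched.

Step 2
Reactants: 4 (R)-9-(trimethylsilyl)non-8-yn-4-ol
Product: 5 (R)-tert-butyldimethyl{[9-(trimethylsilyl)non-8-yn-4-yl]oxy}silane
Conditions: TBSCl, imidazole, DMF, rt
Reagents that add atoms: tert-butyldimethylsilyl chloride, CC(C)(C)[Si](C)(C)Cl
Why: Standard silylation of a secondary alcohol; the TBS ether masks the C5' hydroxyl so that only the C3 hydroxyl is free at the esterification.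

Step 3
Reactants: 5 (R)-tert-butyldimethyl{[9-(trimethylsilyl)non-8-yn-4-yl]oxy}silane
Product: 6 (R)-tert-butyldimethyl(non-8-yn-4-yloxy)silane
Conditions: K2CO3 (cat.), MeOH, rt
Reagents that add atoms: none
Why: Base-catalysed methanolysis cleaves the C(sp)–Si bond selectively, the O–Si bond of the hindered TBS ether being inert to K2CO3/MeOH.

Step 4
Reactants: 6 (R)-tert-butyldimethyl(non-8-yn-4-yloxy)silane; 7 allyl bromide
Product: 8 (R)-tert-butyl(dodec-11-en-8-yn-4-yloxy)dimethylsilane
Conditions: CuI (0.2 equiv), NaI, K2CO3, DMF, rt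
Reagents that add atoms: none
Why: Copper-acetylide allylation of the terminal alkyne gives the skipped enyne, whose terminal alkene is the handle for the later hydroboration.

Step 5
Reactants: 9 (R)-1-(furan-2-yl)ethan-1-amine
Product: 10 tert-butyl N-[(1R)-1-(furan-2-yl)ethyl]carbamate
Conditions: Boc2O, CH2Cl2, rt
Reagents that add atoms: di-tert-butyl dicarbonate, CC(C)(C)OC(=O)OC(=O)OC(C)(C)C
Why: Carbamate formation on the primary amine; the Boc group supplies the N–H acidity and electron withdrawal needed for the aza-Achmatowicz reaction and later the A(1,3) strain that steers steps 9 to 11.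

Step 6
Reactants: 10 tert-butyl N-[(1R)-1-(furan-2-yl)ethyl]carbamate
Product: 11 tert-butyl N-[(1R)-1-(5-bromofuran-2-yl)ethyl]carbamate
Conditions: NBS, dry DMF, −20 °C, dark; used without storage
Reagents that add atoms: N-bromosuccinimide, O=C1CCC(=O)N1Br
Why: Electrophilic aromatic bromination of a 2-substituted furan goes to the free α-position (C5) under anhydrous conditions, the stereocentre next to the ring not being involved.

Step 7
Reactants: 8 (R)-tert-butyl(dodec-11-en-8-yn-4-yloxy)dimethylsilane; 11 tert-butyl N-[(1R)-1-(5-bromofuran-2-yl)ethyl]carbamate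
Product: 13 tert-butyl N-[(1R)-1-{5-[(9R)-9-[(tert-butyldimethylsilyl)oxy]dodec-4-yn-1-yl]furan-2-yl}ethyl]carbamate, via B-alkyl-9-BBN borane 12 (not isolated)
Conditions: 8, 9-BBN, THF, 0 °C → rt; then 11, Pd(dppf)Cl2 (5 mol %), aq. K3PO4, DMF, 50 °C
Reagents that add atoms: 9-borabicyclo[3.3.1]nonane, B1C2CCCC1CCC2 (present in intermediate 12 only)
Why: 9-BBN hydroborates the terminal alkene anti-Markovnikov much faster than the internal alkyne, and the B-alkyl Suzuki–Miyaura coupling joins the primary alkylborane to the bromofuran without touching either stereocentre.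

Step 8
Reactants: 13 tert-butyl N-[(1R)-1-{5-[(9R)-9-[(tert-butyldimethylsilyl)oxy]dodec-4-yn-1-yl]furan-2-yl}ethyl]carbamate
Product: 14 tert-butyl (2R)-6-[(9R)-9-[(tert-butyldimethylsilyl)oxy]dodec-4-yn-1-yl]-6-hydroxy-2-methyl-3-oxo-3,6-dihydropyridine-1(2H)-carboxylate (C6 epimers)
Conditions: mCPBA, CH2Cl2, 0 °C
Reagents that add atoms: 3-chloroperbenzoic acid, OOC(=O)c1cccc(Cl)c1
Why: Aza-Achmatowicz reaction: peracid oxidation of the furan gives a cis-enedione that is trapped by the carbamate nitrogen as the six-membered hemiaminal, so the flat furan (C2–C5 = C3, C4, C4a, C8a) becomes the piperidinone ring with C2 unchanged.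

Step 9
Reactants: 14 tert-butyl (2R)-6-[(9R)-9-[(tert-butyldimethylsilyl)oxy]dodec-4-yn-1-yl]-6-hydroxy-2-methyl-3-oxo-3,6-dihydropyridine-1(2H)-carboxylate
Product: 15 tert-butyl (2R,6R)-6-[(9R)-9-[(tert-butyldimethylsilyl)oxy]dodec-4-yn-1-yl]-2-methyl-3-oxo-3,6-dihydropyridine-1(2H)-carboxylate (2,6-trans)
Conditions: Et3SiH, BF3·OEt2, CH2Cl2, −78 → −40 °C
Reagents that add atoms: none
Why: Ionic reduction of the hemiaminal: BF3 ionises it to the N-acyliminium ion, A(1,3) strain with Boc holds the C2 methyl pseudoaxial, and Et3SiH should deliver hydride axially on the methyl-bearing face, so that H8a ends cis to the methyl and the chain trans (6R).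

Step 10
Reactants: 15 tert-butyl (2R,6R)-6-[(9R)-9-[(tert-butyldimethylsilyl)oxy]dodec-4-yn-1-yl]-2-methyl-3-oxo-3,6-dihydropyridine-1(2H)-carboxylate
Product: 16 tert-butyl (2R,4aS,5E,8aR)-5-[(5R)-5-[(tert-butyldimethylsilyl)oxy]octylidene]-2-methyl-3-oxooctahydroquinoline-1(2H)-carboxylate
Conditions: Ni(cod)2 (10 mol %), PBu3 (20 mol %), Et3B (3 equiv), MeOH/THF (8:1), 50 °C
Reagents that add atoms: none
Why: Ni(0) binds the alkyne and the enone of 15 and undergoes oxidative cyclisation, forming the C4a–C5 bond and an alkenyl-nickel/O-bound nickel enolate metallacycle; methanol protonates the enolate (giving the C4 methylene), Et3B transfers ethyl to nickel, and β-hydride elimination followed by C–H reductive elimination places hydrogen on C1' cis to C4a, which is the E-alkylidene. The closest known reaction type is the nickel-catalysed reductive coupling and cyclisation of enones with alkynes. The carbocycle closes in a 6-exo-dig mode, the enone β-carbon C4a bonding to the proximal alkyne carbon C5 while C1' stays exocyclic. The new stereocentre C4a is controlled by C8a: A(1,3) strain with N-Boc keeps the C8a tether pseudoaxial, so the alkyne can reach only the face of C4a on which the tether stands, which gives the cis ring fusion (4aS). The step needs hydrogen rather than ethyl termination and no enolisation at C2; the phosphine/Et3B/MeOH system and the neutral medium are chosen for this, and in the nearly planar enone the 2,6-trans arrangement with both substituents pseudoaxial on opposite faces should be the more stable one, so C2 should hold.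

Step 11
Reactants: 16 tert-butyl (2R,4aS,5E,8aR)-5-[(5R)-5-[(tert-butyldimethylsilyl)oxy]octylidene]-2-methyl-3-oxooctahydroquinoline-1(2H)-carboxylate
Product: 17 tert-butyl (2R,3R,4aS,5E,8aR)-5-[(5R)-5-[(tert-butyldimethylsilyl)oxy]octylidene]-3-hydroxy-2-methyloctahydroquinoline-1(2H)-carboxylate
Conditions: L-Selectride, THF, −78 °C; then H2O
Reagents that add atoms: none
Why: Diastereoselective ketone reduction: the bulky hydride should attack the C3 carbonyl from the face away from the adjacent C2 methyl group, as is usual for N-Boc-2-alkylpiperidin-3-ones, giving the 2,3-cis (3R) alcohol.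

Step 12
Reactants: 17 tert-butyl (2R,3R,4aS,5E,8aR)-5-[(5R)-5-[(tert-butyldimethylsilyl)oxy]octylidene]-3-hydroxy-2-methyloctahydroquinoline-1(2H)-carboxylate
Product: 18 tert-butyl (2R,3R,4aS,5S,8aR)-5-[(5R)-5-[(tert-butyldimethylsilyl)oxy]octyl]-3-hydroxy-2-methyloctahydroquinoline-1(2H)-carboxylate
Conditions: H2 (1 atm), PtO2, EtOAc, rt
Reagents that add atoms: none
Why: Heterogeneous hydrogenation of the exocyclic alkene should take place from the convex face of the cis-fused bicycle (the face of H4a and H8a, away from the piperidine ring), which sets C5 (S) with H5 cis to H4a and H8a.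

Step 13
Reactants: 18 tert-butyl (2R,3R,4aS,5S,8aR)-5-[(5R)-5-[(tert-butyldimethylsilyl)oxy]octyl]-3-hydroxy-2-methyloctahydroquinoline-1(2H)-carboxylate; 19 (2E)-oct-2-enoic acid
Product: 20 tert-butyl (2R,3R,4aS,5S,8aR)-5-[(5R)-5-[(tert-butyldimethylsilyl)oxy]octyl]-2-methyl-3-{[(2E)-oct-2-enoyl]oxy}octahydroquinoline-1(2H)-carboxylate
Conditions: DIC, DMAP, CH2Cl2, 0 °C → rt
Reagents that add atoms: none
Why: Carbodiimide/DMAP (Steglich) esterification of the only free hydroxyl, with nitrogen and the C5' oxygen both protected.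

Step 14
Reactants: 20 tert-butyl (2R,3R,4aS,5S,8aR)-5-[(5R)-5-[(tert-butyldimethylsilyl)oxy]octyl]-2-methyl-3-{[(2E)-oct-2-enoyl]oxy}octahydroquinoline-1(2H)-carboxylate
Product: 21 (2R,3R,4aS,5S,8aR)-5-[(5R)-5-hydroxyoctyl]-2-methyldecahydroquinolin-3-yl (2E)-oct-2-enoate
Conditions: TFA/H2O (9:1), 0 °C → rt; then aq. NaHCO3
Reagents that add atoms: none
Why: Acidolysis removes the Boc group and the TBS ether in one operation, while the conjugated ester and all stereocentres are stable to aqueous TFA.

**Compound list**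

1 | (R)-2-propyloxirane | CCC[C@@H]1CO1 | starting material
2 | (4-bromobut-1-yn-1-yl)trimethylsilane | C[Si](C)(C)C#CCCBr | starting material
3 | [4-(trimethylsilyl)but-3-yn-1-yl]magnesium bromide | C[Si](C)(C)C#CCC[Mg]Br | intermediate
4 | (R)-9-(trimethylsilyl)non-8-yn-4-ol | CCC[C@@H](O)CCCC#C[Si](C)(C)C | intermediate
5 | (R)-tert-butyldimethyl{[9-(trimethylsilyl)non-8-yn-4-yl]oxy}silane | CCC[C@@H](O[Si](C)(C)C(C)(C)C)CCCC#C[Si](C)(C)C | intermediate
6 | (R)-tert-butyldimethyl(non-8-yn-4-yloxy)silane | CCC[C@@H](O[Si](C)(C)C(C)(C)C)CCCC#C | intermediate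
7 | allyl bromide | C=CCBr | starting material
8 | (R)-tert-butyl(dodec-11-en-8-yn-4-yloxy)dimethylsilane | CCC[C@@H](O[Si](C)(C)C(C)(C)C)CCCC#CCC=C | intermediate
9 | (R)-1-(furan-2-yl)ethan-1-amine | C[C@@H](N)c1ccco1 | starting material
10 | tert-butyl N-[(1R)-1-(furan-2-yl)ethyl]carbamate | C[C@@H](NC(=O)OC(C)(C)C)c1ccco1 | intermediate
11 | tert-butyl N-[(1R)-1-(5-bromofuran-2-yl)ethyl]carbamate | C[C@@H](NC(=O)OC(C)(C)C)c1ccc(Br)o1 | intermediate
12 | 9-[(9R)-9-[(tert-butyldimethylsilyl)oxy]dodec-4-yn-1-yl]-9-borabicyclo[3.3.1]nonane | CCC[C@@H](O[Si](C)(C)C(C)(C)C)CCCC#CCCCB1C2CCCC1CCC2 | intermediate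
13 | tert-butyl N-[(1R)-1-{5-[(9R)-9-[(tert-butyldimethylsilyl)oxy]dodec-4-yn-1-yl]furan-2-yl}ethyl]carbamate | C[C@@H](NC(=O)OC(C)(C)C)c1ccc(CCCC#CCCC[C@H](O[Si](C)(C)C(C)(C)C)CCC)o1 | intermediate
14 | tert-butyl (2R)-6-[(9R)-9-[(tert-butyldimethylsilyl)oxy]dodec-4-yn-1-yl]-6-hydroxy-2-methyl-3-oxo-3,6-dihydropyridine-1(2H)-carboxylate | O=C1C=CC(O)(CCCC#CCCC[C@H](O[Si](C)(C)C(C)(C)C)CCC)N(C(=O)OC(C)(C)C)[C@@H]1C | intermediate
15 | tert-butyl (2R,6R)-6-[(9R)-9-[(tert-butyldimethylsilyl)oxy]dodec-4-yn-1-yl]-2-methyl-3-oxo-3,6-dihydropyridine-1(2H)-carboxylate | O=C1C=C[C@@H](CCCC#CCCC[C@H](O[Si](C)(C)C(C)(C)C)CCC)N(C(=O)OC(C)(C)C)[C@@H]1C | intermediate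
16 | tert-butyl (2R,4aS,5E,8aR)-5-[(5R)-5-[(tert-butyldimethylsilyl)oxy]octylidene]-2-methyl-3-oxooctahydroquinoline-1(2H)-carboxylate | O=C1C[C@H]2/C(=C/CCC[C@H](O[Si](C)(C)C(C)(C)C)CCC)CCC[C@H]2N(C(=O)OC(C)(C)C)[C@@H]1C | intermediate
17 | tert-butyl (2R,3R,4aS,5E,8aR)-5-[(5R)-5-[(tert-butyldimethylsilyl)oxy]octylidene]-3-hydroxy-2-methyloctahydroquinoline-1(2H)-carboxylate | O[C@@H]1C[C@H]2/C(=C/CCC[C@H](O[Si](C)(C)C(C)(C)C)CCC)CCC[C@H]2N(C(=O)OC(C)(C)C)[C@@H]1C | intermediate
18 | tert-butyl (2R,3R,4aS,5S,8aR)-5-[(5R)-5-[(tert-butyldimethylsilyl)oxy]octyl]-3-hydroxy-2-methyloctahydroquinoline-1(2H)-carboxylate | O[C@@H]1C[C@H]2[C@@H](CCCC[C@H](O[Si](C)(C)C(C)(C)C)CCC)CCC[C@H]2N(C(=O)OC(C)(C)C)[C@@H]1C | intermediate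
19 | (2E)-oct-2-enoic acid | CCCCC/C=C/C(=O)O | starting material
20 | tert-butyl (2R,3R,4aS,5S,8aR)-5-[(5R)-5-[(tert-butyldimethylsilyl)oxy]octyl]-2-methyl-3-{[(2E)-oct-2-enoyl]oxy}octahydroquinoline-1(2H)-carboxylate | CCCCC/C=C/C(=O)O[C@@H]1C[C@H]2[C@@H](CCCC[C@H](O[Si](C)(C)C(C)(C)C)CCC)CCC[C@H]2N(C(=O)OC(C)(C)C)[C@@H]1C | intermediate
21 | (2R,3R,4aS,5S,8aR)-5-[(5R)-5-hydroxyoctyl]-2-methyldecahydroquinolin-3-yl (2E)-oct-2-enoate | CCCCC/C=C/C(=O)O[C@@H]1C[C@H]2[C@@H](CCCC[C@H](O)CCC)CCC[C@H]2N[C@@H]1C | target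

**Step count and risks**

Total steps: 14. Longest linear sequence: 12 (steps 1–4, then 7–14).

Steps most likely to fail:

Step 10 (key step). The oxidative cyclisation to the six-membered ring may be slow, so that simple conjugate reduction of the enone, alkyne oligomerisation or enolisation at C2 compete. The fallback sets out from 15 and comes back at 16 and makes no new compound (F0). It is a hydropalladation-initiated reductive enyne cyclisation (Pd2(dba)3·CHCl3, P(o-tol)3, AcOH, Et3SiH, toluene, rt). Here a Pd–H species adds syn across the alkyne, the alkenyl-palladium adds to the enone β-carbon C4a on the tether face, and the palladium enolate is reduced by the silane. This is a different organometallic manifold (hydrometalation/carbometalation instead of metallacycle formation) and should give the same E-alkylidene, cis-fused ketone 16.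

Step 9. Hydride may be delivered to the wrong face of the flat, fully conjugated N-acyliminium ion, or the ion may lose the C2 proton and aromatise to a 3-pyridinol. The fallback sets out from 14 and comes back at 15. It moves the hydride delivery to the saturated ring, where axial attack syn to the pseudoaxial C2 substituent is the established course, and then restores the double bond.
- Conjugate reduction of the enone of 14 with Stryker's reagent and PhSiH3 (the internal alkyne is left alone) should give the saturated keto hemiaminal tert-butyl (2R)-6-[(9R)-9-[(tert-butyldimethylsilyl)oxy]dodec-4-yn-1-yl]-6-hydroxy-2-methyl-3-oxopiperidine-1-carboxylate F1.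
- Et3SiH/BF3·OEt2 at −78 °C should reduce its half-chair N-acyliminium ion to the 2,6-trans ketone tert-butyl (2R,6R)-6-[(9R)-9-[(tert-butyldimethylsilyl)oxy]dodec-4-yn-1-yl]-2-methyl-3-oxopiperidine-1-carboxylate F2.
- Kinetic enolisation toward the C4 methylene (LiHMDS, TMSCl, THF, −78 °C) should give the silyl enol ether tert-butyl (2R,6R)-6-[(9R)-9-[(tert-butyldimethylsilyl)oxy]dodec-4-yn-1-yl]-2-methyl-3-[(trimethylsilyl)oxy]-5,6-dihydropyridine-1(2H)-carboxylate F3.
- Saegusa–Ito oxidation (Pd(OAc)2, MeCN) should re-install the C4=C4a double bond and return 15.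

Step 12. Facial selectivity at C5 may be low, or the alkene may migrate into the ring on the metal surface before it is reduced, which would also put C4a at risk. The fallback sets out from 17 and comes back at 18 and makes no new compound (F0). It replaces steric approach control by substrate direction: homogeneous hydrogenation with Crabtree's catalyst (H2, CH2Cl2), in which the free C3 hydroxyl binds iridium. This hydroxyl stands on the same face of the bicycle as the hydrogen required at C5, so it should deliver H2 to that face without alkene migration.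

Further compounds
F1 | step 9 | tert-butyl (2R)-6-[(9R)-9-[(tert-butyldimethylsilyl)oxy]dodec-4-yn-1-yl]-6-hydroxy-2-methyl-3-oxopiperidine-1-carboxylate | O=C1CCC(O)(CCCC#CCCC[C@H](O[Si](C)(C)C(C)(C)C)CCC)N(C(=O)OC(C)(C)C)[C@@H]1C
F2 | step 9 | tert-butyl (2R,6R)-6-[(9R)-9-[(tert-butyldimethylsilyl)oxy]dodec-4-yn-1-yl]-2-methyl-3-oxopiperidine-1-carboxylate | O=C1CC[C@@H](CCCC#CCCC[C@H](O[Si](C)(C)C(C)(C)C)CCC)N(C(=O)OC(C)(C)C)[C@@H]1C
F3 | step 9 | tert-butyl (2R,6R)-6-[(9R)-9-[(tert-butyldimethylsilyl)oxy]dodec-4-yn-1-yl]-2-methyl-3-[(trimethylsilyl)oxy]-5,6-dihydropyridine-1(2H)-carboxylate | C[Si](C)(C)OC1=CC[C@@H](CCCC#CCCC[C@H](O[Si](C)(C)C(C)(C)C)CCC)N(C(=O)OC(C)(C)C)[C@@H]1C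
F0 | step 10 | none | none
F0 | step 12 | none | none
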